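Each millimolar of starting material charged faces a fork between dissolved gas and target, and the flasks below differ in the charge.

    gas phase ⇌ dissolved gas, rate k1*(csat - [dissolved gas]) (k1 = 0.18 h⁻¹, csat = 1.5 mM)
    starting material + dissolved gas → target (k2 = 22 M⁻¹ h⁻¹)
    starting material + target → side product (k3 = 2.9 M⁻¹ h⁻¹)
    starting material ⇌ dormant form (K4 = 1.8, k4 = 0.038 h⁻¹)

in all of them: gas phase 1.5 mM (held); time 30 h

| charge | starting material |
|---|---|
| dawn | 4.0 mM |
| summer | 6.0 mM |
| noon | 10 mM |

- in percentages every species weighs as the starting material in it: one side product counts as two
- at the start none of the gas is dissolved
- "hardly changes" means that all values lie within two and a half points (for a concentration: within two and a half percent of the largest)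
- run time (dawn): 30 h

- amount of target at the end, in percent of the starting material charged for dawn, summer, noon, in this order
- the course of these numbers from the first flask to the last (falls, then rises / falls all the way / rises all the way / rises, then falls / hardly changes)

First comes the main step by itself, with dissolved gas taken at saturation. Starting material then decays in a pseudo-first-order way with the apparent constant 0.0330 h⁻¹. So 62.8% of the charge becomes target in 30 h, at each charge.

Now the dormant form is added. Its exchange with starting material, both ways together, relaxes in dawn with a half-life of 11.7 h, shorter than the run, so the equilibrium is used for the whole reckoning. The free share of starting material plus dormant form is then 35.7%, and the yield drops to 29.8%. This skips the start, when no dormant form stands and none of the gas is dissolved.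

Next comes the gas transfer. With the whole charge taken at that free share, starting material removes dissolved gas at 0.0314 h⁻¹ in dawn and 0.0786 h⁻¹ in noon, against a transfer coefficient of 0.18 h⁻¹. Summer lies between, at 0.0471 h⁻¹. Balancing supply and removal gives reckoned dissolved gas of 1.28 mM, 1.19 mM and 1.04 mM for dawn, summer and noon, so noon sags further than dawn. The yields become 26.0%, 24.4% and 21.8%, in the same order.

The side step comes last. Reckoned end values give 9.32 for dawn, 6.15 for summer and 3.63 for noon. These are values of the fork odds F: the main rate constant times dissolved gas, over the side rate constant times target, which are the odds that a reacting starting material molecule takes dissolved gas rather than target. F also says how many times faster target is made than used up. Target grows from nothing, so the loss over the run is taken as 0.5 of the inverse of the end F. The reckoning therefore commits to 24.6%, 22.4% and 18.8%, falling all the way.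

The forecast says 31%, 28% and 23%, each above this reckoning, and falls all the way, on the grounds that “a larger charge pulls the dissolved gas down”.

The simulation gives 29.4%, 26.5% and 21.7%; the course falls all the way. At the end of dawn, target is made 8.41 times faster than it is used up, against the reckoned 9.32. At the end of noon, the dissolved gas and target standing in the flask give F = 3.79, lower than in dawn and against the reckoned 3.63, and side product stands at 8.72%.

The constants used here are those of an exercise; the run is a simulation.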